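**Retrosynthetic overview**

1. Target 30 comes from its pentadeca-O-benzyl ether 29 by hydrogenolysis; the 16-membered ring of 29 is closed last, at the interflavan bond upper C4–lower C8, by Friedel–Crafts capture of the upper flavan-4-yl cation.
2. Before that, ring C of the lower unit is closed at C4–C4a. In seco ester 25 the lower half is an acyclic erythro 3-aryl-3-aryloxypropane-1,2-diol whose primary oxygen (O4) carries the bridging galloyl acid; triflation of C3–OH lets the ester carbonyl displace the triflate with inversion, and the arene opens the resulting acyloxonium ion at C4.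
3. Enabling feature: C4a is a free carbon of the phloroglucinol-type ring A of the lower unit (ortho to O1 and O5, para to O7), held to C4 by the chain O1–C2–C3; and the C3 oxygen of the target bears the bridging galloyl carbonyl, which in the precursor sits on the neighbouring O4 and can bridge C3/C4.
4. 25 comes from upper-unit acid 20 and diol 24. Both halves start from aryl aldehydes (Wittig, Luche, Sharpless epoxidation, benzylic epoxide opening by 3,5-bis(benzyloxy)phenol). Upper ring C is made by epoxide–arene cyclisation, C3 is corrected by oxidation–reduction, and C4 is activated with DDQ.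
5. The diaryl ether comes from an Ullmann coupling of 3 and 5. Ring order: upper ring C (step 10), lower ring C (step 21), macrocycle (step 22).

Key step: step 21

Remark: flavan numbering is used; the upper unit is the flavan substituted at C4, the lower unit the flavan with CH2 at C4, primes mark the rings B; 1, 4, 10 and 18 are assumed to be purchasable.

**Route**

Step 1
Reactants: 1 gallic acid
Product: 2 allyl gallate (prop-2-enyl 3,4,5-trihydroxybenzoate)
Conditions: allyl alcohol (solvent), TsOH·H2O (cat.), reflux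
Reagents that add atoms: allyl alcohol, C=CCO
Why: Fischer esterification in neat allyl alcohol should esterify only the carboxylic acid, the phenols being inert under acid catalysis.

Step 2
Reactants: 2 allyl gallate
Product: 3 allyl 3,4-bis(benzyloxy)-5-hydroxybenzoate
Conditions: BnBr (2 equiv), K2CO3, DMF, 0 °C to rt
Reagents that add atoms: benzyl bromide, BrCc1ccccc1
Why: Williamson benzylation follows phenol acidity (4-OH para to the ester first, then one of the two equivalent meta hydroxyls), so two equivalents should give mainly the 3,4-dibenzyl ether with one meta phenol left free.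

Step 3
Reactants: 4 3,4,5-tris(benzyloxy)benzaldehyde
Product: 5 2-bromo-3,4,5-tris(benzyloxy)benzaldehyde
Conditions: NBS, MeCN, rt, dark
Reagents that add atoms: N-bromosuccinimide, O=C1CCC(=O)N1Br
Why: electrophilic aromatic bromination should occur at the only free ring position type (C2/C6, ortho and para to benzyloxy groups), as known for 3,4,5-trialkoxybenzaldehydes.

Step 4
Reactants: 3 allyl 3,4-bis(benzyloxy)-5-hydroxybenzoate; 5 2-bromo-3,4,5-tris(benzyloxy)benzaldehyde
Product: 6 allyl 3,4-bis(benzyloxy)-5-[2,3,4-tris(benzyloxy)-6-formylphenoxy]benzoate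
Conditions: CuI (cat.), N,N-dimethylglycine, Cs2CO3, 1,4-dioxane, 100 °C
Reagents that add atoms: none
Why: Ullmann-type copper-catalysed diaryl ether coupling, assisted by the ortho-formyl group of the bromide, should join the phenol oxygen of 3 to C2 of 5 without touching ester or aldehyde.

Step 5
Reactants: 6 diaryl ether aldehyde
Product: 7 allyl 3,4-bis(benzyloxy)-5-{2,3,4-tris(benzyloxy)-6-[(E)-3-oxoprop-1-enyl]phenoxy}benzoate
Conditions: Ph3P=CHCHO, toluene, 80 °C
Reagents that add atoms: (triphenylphosphoranylidene)acetaldehyde, O=CC=P(c1ccccc1)(c1ccccc1)c1ccccc1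
Why: Wittig olefination with the stabilised formylmethylene ylide should give the (E)-enal and leave the allyl ester alone.

Step 6
Reactants: 7 (E)-enal
Product: 8 allyl 3,4-bis(benzyloxy)-5-{2,3,4-tris(benzyloxy)-6-[(E)-3-hydroxyprop-1-enyl]phenoxy}benzoate
Conditions: NaBH4, CeCl3·7H2O, MeOH/THF, 0 °C
Reagents that add atoms: none
Why: Luche reduction is 1,2-selective for the enal carbonyl and does not reduce the benzoate ester.

Step 7
Reactants: 8 (E)-allylic alcohol
Product: 9 allyl 3,4-bis(benzyloxy)-5-{2,3,4-tris(benzyloxy)-6-[(2S,3S)-3-(hydroxymethyl)oxiran-2-yl]phenoxy}benzoate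
Conditions: Ti(OiPr)4 (cat.), L-(+)-diethyl tartrate, t-BuOOH, 4 Å MS, CH2Cl2, −20 °C
Reagents that add atoms: tert-butyl hydroperoxide, CC(C)(C)OO
Why: Sharpless asymmetric epoxidation; the titanium L-(+)-tartrate catalyst controls the face and should give the (2S,3S)-trans-epoxy alcohol, the isolated allyl ester alkene being unreactive.

Step 8
Reactants: 9 epoxy alcohol; 10 3,5-bis(benzyloxy)phenol
Product: 11 allyl 3,4-bis(benzyloxy)-5-{2,3,4-tris(benzyloxy)-6-[(1R,2S)-1-[3,5-bis(benzyloxy)phenoxy]-2,3-dihydroxypropyl]phenoxy}benzoate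
Conditions: Cs2CO3 (0.3 equiv), DMF, 50 °C
Reagents that add atoms: none
Why: aryloxide opening of a 3-aryl-2,3-epoxy alcohol occurs at the benzylic carbon by SN2 with inversion (a known regiochemistry for 3-arylglycidols), which sets the aryl ether stereocentre as R while the carbinol carbon keeps its configuration.

Step 9
Reactants: 11 diol
Product: 13 allyl 3,4-bis(benzyloxy)-5-{2,3,4-tris(benzyloxy)-6-[(R)-[3,5-bis(benzyloxy)phenoxy]((2S)-oxiran-2-yl)methyl]phenoxy}benzoate, via primary tosylate 12 (not isolated)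
Conditions: TsCl, Et3N, Bu2SnO (cat.), CH2Cl2, 0 °C; then DBU, rt
Reagents that add atoms: none
Why: tin-catalysed sulfonylation is selective for the primary hydroxyl of a 1,2-diol, and base then closes the terminal epoxide by intramolecular Williamson displacement with retention at the secondary carbon.

Step 10
Reactants: 13 aryl glycidyl ether
Product: 14 allyl 3,4-bis(benzyloxy)-5-{2,3,4-tris(benzyloxy)-6-[(2R,3S)-5,7-bis(benzyloxy)-3-hydroxychroman-2-yl]phenoxy}benzoate (2,3-trans)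
Conditions: BF3·OEt2 (0.2 equiv), CH2Cl2, −78 to −40 °C
Reagents that add atoms: none
Why: intramolecular Friedel–Crafts epoxide–arene cyclisation of an aryl glycidyl ether; the electron-rich ortho carbon attacks the terminal epoxide carbon (six-membered closure preferred over five) and the C3–O bond is not touched, so the 2,3-trans chroman-3-ol should result.

Step 11
Reactants: 14 trans-flavan-3-ol
Product: 15 allyl 3,4-bis(benzyloxy)-5-{2,3,4-tris(benzyloxy)-6-[(2R)-5,7-bis(benzyloxy)-3-oxochroman-2-yl]phenoxy}benzoate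
Conditions: Dess–Martin periodinane, CH2Cl2, rt
Reagents that add atoms: none
Why: Dess–Martin oxidation gives the flavan-3-one under non-basic conditions that should not epimerise C2.

Step 12
Reactants: 15 flavan-3-one
Product: 16 allyl 3,4-bis(benzyloxy)-5-{2,3,4-tris(benzyloxy)-6-[(2R,3R)-5,7-bis(benzyloxy)-3-hydroxychroman-2-yl]phenoxy}benzoate (2,3-cis)
Conditions: LiBH(s-Bu)3, THF, −78 °C
Reagents that add atoms: none
Why: the bulky hydride attacks the ketone anti to the 2-aryl group and gives the axial 3-hydroxyl cis to it (the known trans-to-cis correction of protected flavan-3-ols); esters are not reduced at −78 °C.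

Step 13
Reactants: 16 cis-flavan-3-ol
Product: 17 allyl 3,4-bis(benzyloxy)-5-{2,3,4-tris(benzyloxy)-6-[(2R,3R,4S)-5,7-bis(benzyloxy)-4-(2-ethoxyethoxy)-3-hydroxychroman-2-yl]phenoxy}benzoate
Conditions: DDQ, 2-ethoxyethanol, CH2Cl2, rt
Reagents that add atoms: 2-ethoxyethanol, CCOCCO
Why: DDQ abstracts hydride from the benzylic C4 activated by the 5,7-dioxygenated ring A and the alcohol adds to the cation trans to the C3 oxygen (4β), the standard C4 activation of benzylated flavan-3-ols.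

Step 14
Reactants: 17 4-alkoxy flavan-3-ol; 18 3,4,5-tris(benzyloxy)benzoic acid
Product: 19 allyl 3,4-bis(benzyloxy)-5-{2,3,4-tris(benzyloxy)-6-[(2R,3R,4S)-5,7-bis(benzyloxy)-4-(2-ethoxyethoxy)-3-[3,4,5-tris(benzyloxy)benzoyloxy]chroman-2-yl]phenoxy}benzoate
Conditions: EDC·HCl, DMAP, CH2Cl2, rt
Reagents that add atoms: none
Why: Steglich esterification acylates the axial 3-hydroxyl as in known flavan-3-yl gallate syntheses, and the 4-ether and allyl ester are stable to it.

Step 15
Reactants: 19 allyl ester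
Product: 20 3,4-bis(benzyloxy)-5-{2,3,4-tris(benzyloxy)-6-[(2R,3R,4S)-5,7-bis(benzyloxy)-4-(2-ethoxyethoxy)-3-[3,4,5-tris(benzyloxy)benzoyloxy]chroman-2-yl]phenoxy}benzoic acid
Conditions: Pd(PPh3)4 (cat.), morpholine, THF, rt
Reagents that add atoms: none
Why: allyl transfer to morpholine catalysed by zerovalent palladium (Tsuji–Trost deallylation) frees the benzoic acid under neutral conditions that spare benzyl ethers, the galloyl ester and the acid-labile 4-ether.

Step 16
Reactants: 4 3,4,5-tris(benzyloxy)benzaldehyde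
Product: 21 (E)-3-[3,4,5-tris(benzyloxy)phenyl]prop-2-enal
Conditions: Ph3P=CHCHO, toluene, 80 °C
Reagents that add atoms: (triphenylphosphoranylidene)acetaldehyde, O=CC=P(c1ccccc1)(c1ccccc1)c1ccccc1
Why: Wittig olefination with the stabilised ylide should give the (E)-enal.

Step 17
Reactants: 21 (E)-enal
Product: 22 (E)-3-[3,4,5-tris(benzyloxy)phenyl]prop-2-en-1-ol
Conditions: NaBH4, CeCl3·7H2O, MeOH/THF, 0 °C
Reagents that add atoms: none
Why: Luche reduction gives the allylic alcohol by selective 1,2-reduction.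

Step 18
Reactants: 22 (E)-allylic alcohol
Product: 23 {(2S,3S)-3-[3,4,5-tris(benzyloxy)phenyl]oxiran-2-yl}methanol
Conditions: Ti(OiPr)4 (cat.), L-(+)-diethyl tartrate, t-BuOOH, 4 Å MS, CH2Cl2, −20 °C
Reagents that add atoms: tert-butyl hydroperoxide, CC(C)(C)OO
Why: Sharpless asymmetric epoxidation with the L-(+)-tartrate catalyst should give the (2S,3S)-trans-epoxy alcohol.

Step 19
Reactants: 23 epoxy alcohol; 10 3,5-bis(benzyloxy)phenol
Product: 24 (2S,3R)-3-[3,5-bis(benzyloxy)phenoxy]-3-[3,4,5-tris(benzyloxy)phenyl]propane-1,2-diol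
Conditions: Cs2CO3 (0.3 equiv), DMF, 50 °C
Reagents that add atoms: none
Why: as in step 8, the aryloxide opens the epoxide at the benzylic carbon by SN2 with inversion, which sets the future C2 (R) and leaves the future C3 as the erythro (3S) carbinol.

Step 20
Reactants: 20 upper-unit acid; 24 lower seco diol
Product: 25 (2S,3R)-3-[3,5-bis(benzyloxy)phenoxy]-2-hydroxy-3-[3,4,5-tris(benzyloxy)phenyl]propyl ester of acid 20 (ester on the primary oxygen O4 and free secondary C3–OH)
Conditions: EDC·HCl, DMAP (cat.), CH2Cl2, −10 to 0 °C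
Reagents that add atoms: none
Why: carbodiimide (Steglich) esterification is selective for the unhindered primary hydroxyl over the secondary one next to the aryloxybenzyl carbon, so the bridging acid is placed on O4 without protecting groups.

Step 21
Reactants: 25 seco ester
Product: 28 (2R,3R)-5,7-bis(benzyloxy)-2-[3,4,5-tris(benzyloxy)phenyl]chroman-3-yl ester of acid 20 (linear bis-flavan), via secondary triflate 26 (not isolated), via dioxolanylium triflate 27 (not isolated)
Conditions: Tf2O, 2,6-di-tert-butyl-4-methylpyridine, 4 Å MS, CH2Cl2, −78 to −10 °C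
Reagents that add atoms: none
Why: Proposed new method: O-triflation of the only free hydroxyl (C3–OH of the seco lower unit) triggers backside 5-exo-tet attack by the carbonyl oxygen of the adjacent O4 aroyl ester to give the 2-aryl-1,3-dioxolan-2-ylium ion 27, and the ortho carbon of the 3,5-bis(benzyloxy)phenoxy ring (the future C4a) then opens this ion at its primary carbon C4, which forms C4–C4a, closes ring C of the lower unit and leaves the acyl group on O3, its place in the target. The closest known reactions are the displacement of secondary triflates by vicinal esters through acyloxonium ions (the participation step of the Woodward–Prévost reaction), the opening of 2-aryl-1,3-dioxolan-2-ylium ions at their primary carbon by halide (Hanessian–Hullar reaction) and the epoxide–arene cyclisation of step 10; what is new is capture of the acyloxonium ion at carbon by an arene. Ring C closes 6-exo-tet (the C4–O bond that breaks lies outside the new ring) through a fused transition state in which the C3–O bond is antiperiplanar to the forming C4–C4a bond. C3 is set by the stereospecific SN2 inversion of the first event (3S in 25 becomes 3R in 28) while C2 is not touched, so the erythro diol from the trans-epoxide is converted into the 2,3-cis (epi) series. The step needs attack at C4 by one ring carbon only, and the substrate secures this: the two ortho carbons of the phloroglucinol-type ring are equivalent and are the only ones that reach C4 through a six-membered ring, attack at C3 would need a five-membered Friedel–Crafts closure, and the para carbon cannot reach. Competing 1,2-shift of the C2 aryl group should be disfavoured because the 3,4,5-tris(benzyloxy)phenyl ring is a poor participating group (para oxygen twisted out of conjugation, geminal aryloxy group) compared with five-ring ester participation, and the hindered pyridine keeps the medium non-acidic so that the 4-(2-ethoxyethoxy) group of the upper unit survives.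

Step 22
Reactants: 28 linear bis-flavan
Product: 29 pentadeca-O-benzyl ether of the target (macrocycle closed by the bond upper C4–lower C8; upper unit 2R,3R,4R and lower unit 2R,3R)
Conditions: TMSOTf (0.5 equiv), 4 Å MS, CH2Cl2 (1 mM), −40 to −20 °C
Reagents that add atoms: none
Why: the Lewis acid ionises the 4-(2-ethoxyethoxy) ether to the flavan-4-yl cation, which is captured by C8 of the lower ring A trans to the 3-acyloxy and 2-aryl groups (4β, 4R); this is the established interflavan Friedel–Crafts coupling, run here as a tethered 16-membered ring closure at high dilution.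

Step 23
Reactants: 29 protected macrocycle
Product: 30 CNP0601265.1 (target)
Conditions: H2 (1 atm), Pd(OH)2/C, THF/MeOH, rt
Reagents that add atoms: none
Why: hydrogenolysis cleaves all fifteen benzyl ethers while the cyclic C2–O1 ethers, the two esters and the diaryl ether survive, as in known end games of flavan-3-yl gallate syntheses.

**Compound list**

1 | gallic acid | OC(=O)c1cc(O)c(O)c(O)c1 | starting material
2 | allyl gallate | C=CCOC(=O)c1cc(O)c(O)c(O)c1 | intermediate
3 | allyl 3,4-bis(benzyloxy)-5-hydroxybenzoate | C=CCOC(=O)c1cc(O)c(OCc2ccccc2)c(OCc2ccccc2)c1 | intermediate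
4 | 3,4,5-tris(benzyloxy)benzaldehyde | O=Cc1cc(OCc2ccccc2)c(OCc2ccccc2)c(OCc2ccccc2)c1 | starting material
5 | 2-bromo-3,4,5-tris(benzyloxy)benzaldehyde | O=Cc1cc(OCc2ccccc2)c(OCc2ccccc2)c(OCc2ccccc2)c1Br | intermediate
6 | allyl 3,4-bis(benzyloxy)-5-[2,3,4-tris(benzyloxy)-6-formylphenoxy]benzoate | C=CCOC(=O)c1cc(Oc2c(C=O)cc(OCc3ccccc3)c(OCc3ccccc3)c2OCc2ccccc2)c(OCc2ccccc2)c(OCc2ccccc2)c1 | intermediate
7 | (E)-enal of the upper series | C=CCOC(=O)c1cc(Oc2c(/C=C/C=O)cc(OCc3ccccc3)c(OCc3ccccc3)c2OCc2ccccc2)c(OCc2ccccc2)c(OCc2ccccc2)c1 | intermediate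
8 | (E)-allylic alcohol of the upper series | C=CCOC(=O)c1cc(Oc2c(/C=C/CO)cc(OCc3ccccc3)c(OCc3ccccc3)c2OCc2ccccc2)c(OCc2ccccc2)c(OCc2ccccc2)c1 | intermediate
9 | (2S,3S)-epoxy alcohol of the upper series | C=CCOC(=O)c1cc(Oc2c([C@@H]3O[C@H]3CO)cc(OCc3ccccc3)c(OCc3ccccc3)c2OCc2ccccc2)c(OCc2ccccc2)c(OCc2ccccc2)c1 | intermediate
10 | 3,5-bis(benzyloxy)phenol | Oc1cc(OCc2ccccc2)cc(OCc2ccccc2)c1 | starting material
11 | (1R,2S)-1-aryloxy-2,3-diol of the upper series | C=CCOC(=O)c1cc(Oc2c([C@@H](Oc3cc(OCc4ccccc4)cc(OCc4ccccc4)c3)[C@@H](O)CO)cc(OCc3ccccc3)c(OCc3ccccc3)c2OCc2ccccc2)c(OCc2ccccc2)c(OCc2ccccc2)c1 | intermediate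
12 | primary tosylate of 11 | C=CCOC(=O)c1cc(Oc2c([C@@H](Oc3cc(OCc4ccccc4)cc(OCc4ccccc4)c3)[C@@H](O)COS(=O)(=O)c3ccc(C)cc3)cc(OCc3ccccc3)c(OCc3ccccc3)c2OCc2ccccc2)c(OCc2ccccc2)c(OCc2ccccc2)c1 | intermediate (not isolated)
13 | aryl glycidyl ether of the upper series, (R)-ether carbon and (S)-oxirane | C=CCOC(=O)c1cc(Oc2c([C@@H](Oc3cc(OCc4ccccc4)cc(OCc4ccccc4)c3)[C@@H]3CO3)cc(OCc3ccccc3)c(OCc3ccccc3)c2OCc2ccccc2)c(OCc2ccccc2)c(OCc2ccccc2)c1 | intermediate
14 | (2R,3S)-trans-flavan-3-ol of the upper unit | C=CCOC(=O)c1cc(Oc2c([C@H]3Oc4cc(OCc5ccccc5)cc(OCc5ccccc5)c4C[C@@H]3O)cc(OCc3ccccc3)c(OCc3ccccc3)c2OCc2ccccc2)c(OCc2ccccc2)c(OCc2ccccc2)c1 | intermediate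
15 | (2R)-flavan-3-one of the upper unit | C=CCOC(=O)c1cc(Oc2c([C@H]3Oc4cc(OCc5ccccc5)cc(OCc5ccccc5)c4CC3=O)cc(OCc3ccccc3)c(OCc3ccccc3)c2OCc2ccccc2)c(OCc2ccccc2)c(OCc2ccccc2)c1 | intermediate
16 | (2R,3R)-cis-flavan-3-ol of the upper unit | C=CCOC(=O)c1cc(Oc2c([C@H]3Oc4cc(OCc5ccccc5)cc(OCc5ccccc5)c4C[C@H]3O)cc(OCc3ccccc3)c(OCc3ccccc3)c2OCc2ccccc2)c(OCc2ccccc2)c(OCc2ccccc2)c1 | intermediate
17 | (2R,3R,4S)-4-(2-ethoxyethoxy)flavan-3-ol of the upper unit | C=CCOC(=O)c1cc(Oc2c([C@H]3Oc4cc(OCc5ccccc5)cc(OCc5ccccc5)c4[C@H](OCCOCC)[C@H]3O)cc(OCc3ccccc3)c(OCc3ccccc3)c2OCc2ccccc2)c(OCc2ccccc2)c(OCc2ccccc2)c1 | intermediate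
18 | 3,4,5-tris(benzyloxy)benzoic acid | OC(=O)c1cc(OCc2ccccc2)c(OCc2ccccc2)c(OCc2ccccc2)c1 | starting material
19 | 3-O-[3,4,5-tris(benzyloxy)benzoyl] ester of 17 | C=CCOC(=O)c1cc(Oc2c([C@H]3Oc4cc(OCc5ccccc5)cc(OCc5ccccc5)c4[C@H](OCCOCC)[C@H]3OC(=O)c3cc(OCc4ccccc4)c(OCc4ccccc4)c(OCc4ccccc4)c3)cc(OCc3ccccc3)c(OCc3ccccc3)c2OCc2ccccc2)c(OCc2ccccc2)c(OCc2ccccc2)c1 | intermediate
20 | upper-unit benzoic acid (19 without the allyl group) | OC(=O)c1cc(Oc2c([C@H]3Oc4cc(OCc5ccccc5)cc(OCc5ccccc5)c4[C@H](OCCOCC)[C@H]3OC(=O)c3cc(OCc4ccccc4)c(OCc4ccccc4)c(OCc4ccccc4)c3)cc(OCc3ccccc3)c(OCc3ccccc3)c2OCc2ccccc2)c(OCc2ccccc2)c(OCc2ccccc2)c1 | intermediate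
21 | (E)-3-[3,4,5-tris(benzyloxy)phenyl]prop-2-enal | O=C/C=C/c1cc(OCc2ccccc2)c(OCc2ccccc2)c(OCc2ccccc2)c1 | intermediate
22 | (E)-3-[3,4,5-tris(benzyloxy)phenyl]prop-2-en-1-ol | OC/C=C/c1cc(OCc2ccccc2)c(OCc2ccccc2)c(OCc2ccccc2)c1 | intermediate
23 | {(2S,3S)-3-[3,4,5-tris(benzyloxy)phenyl]oxiran-2-yl}methanol | OC[C@@H]1O[C@H]1c1cc(OCc2ccccc2)c(OCc2ccccc2)c(OCc2ccccc2)c1 | intermediate
24 | (2S,3R)-3-[3,5-bis(benzyloxy)phenoxy]-3-[3,4,5-tris(benzyloxy)phenyl]propane-1,2-diol | OC[C@H](O)[C@H](Oc1cc(OCc2ccccc2)cc(OCc2ccccc2)c1)c1cc(OCc2ccccc2)c(OCc2ccccc2)c(OCc2ccccc2)c1 | intermediate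
25 | seco ester (primary ester of 24 with 20, free 2S hydroxyl) | O=C(OC[C@H](O)[C@H](Oc1cc(OCc2ccccc2)cc(OCc2ccccc2)c1)c1cc(OCc2ccccc2)c(OCc2ccccc2)c(OCc2ccccc2)c1)c1cc(Oc2c([C@H]3Oc4cc(OCc5ccccc5)cc(OCc5ccccc5)c4[C@H](OCCOCC)[C@H]3OC(=O)c3cc(OCc4ccccc4)c(OCc4ccccc4)c(OCc4ccccc4)c3)cc(OCc3ccccc3)c(OCc3ccccc3)c2OCc2ccccc2)c(OCc2ccccc2)c(OCc2ccccc2)c1 | intermediate
26 | secondary triflate of 25 | O=C(OC[C@H](OS(=O)(=O)C(F)(F)F)[C@H](Oc1cc(OCc2ccccc2)cc(OCc2ccccc2)c1)c1cc(OCc2ccccc2)c(OCc2ccccc2)c(OCc2ccccc2)c1)c1cc(Oc2c([C@H]3Oc4cc(OCc5ccccc5)cc(OCc5ccccc5)c4[C@H](OCCOCC)[C@H]3OC(=O)c3cc(OCc4ccccc4)c(OCc4ccccc4)c(OCc4ccccc4)c3)cc(OCc3ccccc3)c(OCc3ccccc3)c2OCc2ccccc2)c(OCc2ccccc2)c(OCc2ccccc2)c1 | intermediate (not isolated)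
27 | (4R)-4-[(R)-aryl(aryloxy)methyl]-2-aryl-1,3-dioxolan-2-ylium triflate (2-aryl is the benzoyl ring of 20) | C1(=[O+][C@H](CO1)[C@H](Oc1cc(OCc2ccccc2)cc(OCc2ccccc2)c1)c1cc(OCc2ccccc2)c(OCc2ccccc2)c(OCc2ccccc2)c1)c1cc(Oc2c([C@H]3Oc4cc(OCc5ccccc5)cc(OCc5ccccc5)c4[C@H](OCCOCC)[C@H]3OC(=O)c3cc(OCc4ccccc4)c(OCc4ccccc4)c(OCc4ccccc4)c3)cc(OCc3ccccc3)c(OCc3ccccc3)c2OCc2ccccc2)c(OCc2ccccc2)c(OCc2ccccc2)c1.[O-]S(=O)(=O)C(F)(F)F | intermediate (not isolated)
28 | linear bis-flavan ((2R,3R)-penta-O-benzylepigallocatechin-3-yl ester of 20) | O=C(O[C@@H]1Cc2c(OCc3ccccc3)cc(OCc3ccccc3)cc2O[C@@H]1c1cc(OCc2ccccc2)c(OCc2ccccc2)c(OCc2ccccc2)c1)c1cc(Oc2c([C@H]3Oc4cc(OCc5ccccc5)cc(OCc5ccccc5)c4[C@H](OCCOCC)[C@H]3OC(=O)c3cc(OCc4ccccc4)c(OCc4ccccc4)c(OCc4ccccc4)c3)cc(OCc3ccccc3)c(OCc3ccccc3)c2OCc2ccccc2)c(OCc2ccccc2)c(OCc2ccccc2)c1 | intermediate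
29 | pentadeca-O-benzyl ether of the target | O=C(O[C@@H]1[C@@H]2c3c(OCc4ccccc4)cc(OCc4ccccc4)cc3O[C@@H]1c1cc(OCc4ccccc4)c(OCc4ccccc4)c(OCc4ccccc4)c1Oc1cc(cc(OCc4ccccc4)c1OCc4ccccc4)C(=O)O[C@@H]1Cc3c(OCc4ccccc4)cc(OCc4ccccc4)c2c3O[C@@H]1c1cc(OCc4ccccc4)c(OCc4ccccc4)c(OCc4ccccc4)c1)c1cc(OCc4ccccc4)c(OCc4ccccc4)c(OCc4ccccc4)c1 | intermediate
30 | CNP0601265.1 | O=C(O[C@@H]1[C@@H]2c3c(O)cc(O)cc3O[C@@H]1c1cc(O)c(O)c(O)c1Oc1cc(cc(O)c1O)C(=O)O[C@@H]1Cc3c(O)cc(O)c2c3O[C@@H]1c1cc(O)c(O)c(O)c1)c1cc(O)c(O)c(O)c1 | target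

**Step count and risks**

Total step count: 23. Longest linear sequence: 18 steps (1, 2, 4–15, 20–23).

Steps most likely to fail:

1. Step 21 (proposed new method). The acyloxonium ion may fail to be captured at C4 by the arene: the C2 aryl group may migrate through a phenonium ion, or the upper 4-ether may ionise before ring closure. The fallback uses known chemistry, sets out from acid 20 and returns at 28. Purchased (−)-epigallocatechin F1 would be benzylated on its five phenolic hydroxyls (BnBr, K2CO3, DMF, 0 °C) to 5,7,3',4',5'-penta-O-benzyl-(−)-epigallocatechin F2. Steglich esterification of the 3-hydroxyl of F2 with 20 (EDC·HCl, DMAP, CH2Cl2) would give 28 directly, which then enters step 22 unchanged.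

2. Step 22. Intermolecular oligomerisation, or attack through C6 instead of C8 of the lower ring A, may compete with the 16-membered closure. The fallback forms the interflavan bond first and the ester last; it sets out from allyl ester 19 and returns at 29. Compound 19 would be condensed with an excess of F2 (TMSOTf, CH2Cl2, −40 °C), a coupling known to go to C8 and trans to the 3-acyloxy group, to give the 4β→8 dimer allyl ester F3 with a free lower 3-hydroxyl. Deallylation (Pd(PPh3)4, morpholine) would give seco acid F4, and Yamaguchi macrolactonisation (2,4,6-trichlorobenzoyl chloride, Et3N, then DMAP, toluene, high dilution) onto the lower 3-hydroxyl would give 29.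

3. Step 8 (the same risk applies to step 19). The electron-rich, ambident phenoxide may alkylate at carbon, or the hindered epoxy alcohol may react after Payne rearrangement instead of at the benzylic carbon. The fallback sets out from aldehyde 6 and returns at 16, bypassing steps 8–12. Addition of vinylmagnesium bromide (CH2=CHMgBr, THF, −78 °C) would give the racemic allylic alcohol F5. Sharpless kinetic resolution (Ti(OiPr)4, L-(+)-diisopropyl tartrate, t-BuOOH, 4 Å MS) would give the erythro epoxy alcohol F6. Mitsunobu etherification with phenol 10 (PPh3, DIAD, toluene), with inversion at the benzylic carbon, would give the threo aryl glycidyl ether F7. BF3·OEt2 cyclisation as in step 10 would then give the 2,3-cis flavan-3-ol 16 directly.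

Further compounds
F1 | step 21 | (−)-epigallocatechin (purchased) | O[C@@H]1Cc2c(O)cc(O)cc2O[C@@H]1c1cc(O)c(O)c(O)c1
F2 | step 21 | 5,7,3',4',5'-penta-O-benzyl-(−)-epigallocatechin | O[C@@H]1Cc2c(OCc3ccccc3)cc(OCc3ccccc3)cc2O[C@@H]1c1cc(OCc2ccccc2)c(OCc2ccccc2)c(OCc2ccccc2)c1
F3 | step 22 | 4β→8 dimer allyl ester (19 with its 4-alkoxy group replaced by C8 of F2; free lower 3-hydroxyl) | C=CCOC(=O)c1cc(Oc2c([C@H]3Oc4cc(OCc5ccccc5)cc(OCc5ccccc5)c4[C@H](c4c(OCc5ccccc5)cc(OCc5ccccc5)c5c4O[C@H](c4cc(OCc6ccccc6)c(OCc6ccccc6)c(OCc6ccccc6)c4)[C@H](O)C5)[C@H]3OC(=O)c3cc(OCc4ccccc4)c(OCc4ccccc4)c(OCc4ccccc4)c3)cc(OCc3ccccc3)c(OCc3ccccc3)c2OCc2ccccc2)c(OCc2ccccc2)c(OCc2ccccc2)c1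
F4 | step 22 | seco acid (F3 without the allyl group) | OC(=O)c1cc(Oc2c([C@H]3Oc4cc(OCc5ccccc5)cc(OCc5ccccc5)c4[C@H](c4c(OCc5ccccc5)cc(OCc5ccccc5)c5c4O[C@H](c4cc(OCc6ccccc6)c(OCc6ccccc6)c(OCc6ccccc6)c4)[C@H](O)C5)[C@H]3OC(=O)c3cc(OCc4ccccc4)c(OCc4ccccc4)c(OCc4ccccc4)c3)cc(OCc3ccccc3)c(OCc3ccccc3)c2OCc2ccccc2)c(OCc2ccccc2)c(OCc2ccccc2)c1
F5 | step 8 | allyl 3,4-bis(benzyloxy)-5-[2,3,4-tris(benzyloxy)-6-(1-hydroxyprop-2-enyl)phenoxy]benzoate (racemic) | C=CCOC(=O)c1cc(Oc2c(C(O)C=C)cc(OCc3ccccc3)c(OCc3ccccc3)c2OCc2ccccc2)c(OCc2ccccc2)c(OCc2ccccc2)c1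
F6 | step 8 | erythro epoxy alcohol, (S)-carbinol and (R)-oxirane | C=CCOC(=O)c1cc(Oc2c([C@H](O)[C@H]3CO3)cc(OCc3ccccc3)c(OCc3ccccc3)c2OCc2ccccc2)c(OCc2ccccc2)c(OCc2ccccc2)c1
F7 | step 8 | threo aryl glycidyl ether, (R)-ether carbon and (R)-oxirane | C=CCOC(=O)c1cc(Oc2c([C@@H](Oc3cc(OCc4ccccc4)cc(OCc4ccccc4)c3)[C@H]3CO3)cc(OCc3ccccc3)c(OCc3ccccc3)c2OCc2ccccc2)c(OCc2ccccc2)c(OCc2ccccc2)c1
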